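**Retrosynthetic overview**

1. Numbering: C1 = prenylated bridgehead beside C8 (CMe2); C2–C3–C4 = aroyl β-diketone bridge; C5 = bridgehead carrying the dienyl side chain (C10, C11 …); C6; C7 (prenyl); C9 = bridging ketone. Ring A = C1–C2–C3–C4–C5–C9, ring B = C1–C9–C5–C6–C7–C8.
2. Enabling feature: C9, C2 and C4 of ring A plus the exocyclic aroyl C=O form a 1,3,5,7-tetracarbonyl chain folded on the quaternary carbons C1 and C5. Its C9–C1–C2–C3–C(aroyl) part can be stored as an enol lactone (a 3,3-disubstituted 6-arylpyran-2,4-dione) in which C9 is an acyl donor and C3 a masked nucleophile.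
3. Key disconnection (C5–C9 and C3–C4): an ester enolate at C5, on the chain attached to C1, attacks C9 and closes ring B; the expelled ring oxygen becomes the aroyl C=O and its diketonate carbon C3 attacks the C4 ester, closing ring A. Only removal of the catechol silyl groups follows.
4. Pyranedione ester 25 ⇐ Horner–Wadsworth–Emmons union at C6 of aldehyde 16 with the limonene-derived phosphonate 23, then conjugate reduction. 16 ⇐ gold-catalysed cyclization of a tert-butyl β-keto ynoate, made by opening the α-quaternary δ-lactone 9 with the aryl acetylide (lactone C=O = C2, ring O on C6, ester = C9 from CO2).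
5. Stereocentres: C7 by Evans alkylation of a 3,3-dimethylglutarate imide; C1 on the lactone template (CO2 trans to the C7 prenyl); the side-chain centre from (R)-limonene oxide; C5 in the key step. Ring order: template lactone, pyranedione, ring B, ring A.

Key step: step 20

Remark: the β-triketone of 28 and 29 is written as one enol tautomer (C4–OH) and descriptors refer to that form; Ar = 3,4-bis(tert-butyldimethylsilyloxy)phenyl, prenyl = 3-methylbut-2-en-1-yl.

**Route**

Step 1
Reactants: 1 5-methoxy-3,3-dimethyl-5-oxopentanoic acid (monomethyl 3,3-dimethylglutarate); 2 (4S)-4-benzyl-1,3-oxazolidin-2-one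
Product: 3 methyl 5-[(4S)-4-benzyl-2-oxo-1,3-oxazolidin-3-yl]-3,3-dimethyl-5-oxopentanoate
Conditions: PivCl, Et3N, THF, −20 °C; then 2, LiCl, −20 °C → rt
Reagents that add atoms: none
Why: N-acylation of the LiCl-activated oxazolidinone by the mixed pivalic anhydride of 1 attaches the auxiliary for an Evans alkylation; no stereocentre is formed.

Step 2
Reactants: 3
Product: 4 methyl (4S)-4-{[(4S)-4-benzyl-2-oxo-1,3-oxazolidin-3-yl]carbonyl}-3,3,7-trimethyloct-6-enoate
Conditions: NaN(SiMe3)2, THF, −78 °C; prenyl bromide, −78 → −40 °C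
Reagents that add atoms: prenyl bromide CC(C)=CCBr
Why: Evans asymmetric alkylation: the chelated Z-sodium enolate of the imide (far more acidic than the methyl ester) should be prenylated on the face opposite the benzyl group, which sets C7 of the target.

Step 3
Reactants: 4
Product: 6 (5S)-4,4-dimethyl-5-(3-methylbut-2-en-1-yl)oxan-2-one, via hydroxy ester 5 (not isolated)
Conditions: NaBH4, THF/H2O, 0 °C → rt; then PPTS (cat.), PhMe, 60 °C
Reagents that add atoms: none
Why: borohydride reductive cleavage of the N-acyloxazolidinone spares the methyl ester, and acid-catalysed lactonization (gem-dimethyl effect) gives the δ-lactone template; the stereocentre is not involved.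

Step 4
Reactants: 6
Product: 7 (5S)-4,4-dimethyl-3,5-bis(3-methylbut-2-en-1-yl)oxan-2-one (C3 epimers)
Conditions: LiN(i-Pr)2, THF, −78 °C; prenyl bromide, −78 → −20 °C
Reagents that add atoms: prenyl bromide CC(C)=CCBr
Why: alkylation of the lactone lithium enolate with an allylic bromide; the C3 centre needs no control because it is re-enolized in step 5.

Step 5
Reactants: 7
Product: 8 (3R,5S)-4,4-dimethyl-3,5-bis(3-methylbut-2-en-1-yl)-2-oxooxane-3-carboxylic acid
Conditions: LiN(i-Pr)2, THF, −78 → −40 °C; CO2, −78 °C; AcOH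
Reagents that add atoms: carbon dioxide O=C=O
Why: carboxylation of the fully substituted lactone enolate with the smallest C-electrophile; with the C5 prenyl pseudo-equatorial, CO2 should enter axially, anti to the pseudo-axial C4 methyl and so trans to the C5 prenyl, which sets the quaternary carbon (C1 of the target) with both prenyl groups cis on the lactone.

Step 6
Reactants: 8
Product: 9 tert-butyl (3S,5S)-4,4-dimethyl-3,5-bis(3-methylbut-2-en-1-yl)-2-oxooxane-3-carboxylate
Conditions: tert-butyl 2,2,2-trichloroacetimidate, cyclohexane/CH2Cl2, rt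
Reagents that add atoms: tert-butyl 2,2,2-trichloroacetimidate CC(C)(C)OC(=N)C(Cl)(Cl)Cl
Why: imidate esterification transfers a tert-butyl cation to the carboxyl oxygen, so the congested acyl carbon is not attacked, and the ester is inert in steps 9–10 and ionizable in step 11; the descriptor changes only through CIP priority.

Step 7
Reactants: 10 3,4-dihydroxybenzaldehyde
Product: 11 3,4-bis{[tert-butyl(dimethyl)silyl]oxy}benzaldehyde
Conditions: TBSCl, imidazole, DMF, rt
Reagents that add atoms: tert-butyldimethylsilyl chloride CC(C)(C)[Si](C)(C)Cl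
Why: silyl ether formation masks the catechol against organolithiums and amide bases and allows fluoride release at the end.

Step 8
Reactants: 11
Product: 12 4-(2,2-dibromoethenyl)-1,2-bis{[tert-butyl(dimethyl)silyl]oxy}benzene
Conditions: CBr4, PPh3, Zn, CH2Cl2, 0 °C → rt
Reagents that add atoms: carbon tetrabromide BrC(Br)(Br)Br
Why: Corey–Fuchs (Ramirez) dibromo-olefination of the aldehyde by the dibromomethylene ylide.

Step 9
Reactants: 12; 9
Product: 14 tert-butyl (2S)-2-(3-Ar-prop-2-ynoyl)-2-[(3S)-3-(hydroxymethyl)-2,6-dimethylhept-5-en-2-yl]-5-methylhex-4-enoate, via lithium arylacetylide 13 (not isolated)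
Conditions: 12, n-BuLi (2.05 equiv), THF, −78 → 0 °C; then 9, −78 °C; AcOH, −78 °C
Reagents that add atoms: none
Why: the second Corey–Fuchs stage (Br–Li exchange, Fritsch–Buttenberg–Wiechell rearrangement) gives acetylide 13, which should add once to the δ-lactone carbonyl (the lactolate is stable at −78 °C) while the tert-butyl ester is inert; the lactone carbon becomes ynone carbon C2, C6 is released as the alcohol and C1 is untouched.

Step 10
Reactants: 14
Product: 15 tert-butyl (2S)-2-(3-Ar-prop-2-ynoyl)-2-[(3S)-3-formyl-2,6-dimethylhept-5-en-2-yl]-5-methylhex-4-enoate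
Conditions: Dess–Martin periodinane, CH2Cl2, 0 °C → rt
Reagents that add atoms: none
Why: Dess–Martin oxidation of the primary alcohol under neutral conditions should give the aldehyde without epimerizing the adjacent C7 centre or touching the ynone.

Step 11
Reactants: 15
Product: 16 (2S)-2-{2-[(3S)-6-Ar-3-(3-methylbut-2-en-1-yl)-2,4-dioxo-3,4-dihydro-2H-pyran-3-yl]propan-2-yl}-5-methylhex-4-enal
Conditions: (Ph3P)AuNTf2 (5 mol %), AcOH, MeNO2, rt
Reagents that add atoms: none
Why: gold-catalysed 6-endo-dig cyclization of a tert-butyl 3-oxoalk-4-ynoate (π-activation of the ynone, attack of the ester carbonyl oxygen, loss of 2-methylpropene) gives the 3,3-disubstituted 6-arylpyran-2,4-dione without a free β-keto acid and without change at C1.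

Step 12
Reactants: 17 (4R)-1-methyl-4-(prop-1-en-2-yl)-7-oxabicyclo[4.1.0]heptane ((R)-limonene 1,2-oxide, cis/trans mixture)
Product: 18 (3R)-6-oxo-3-(prop-1-en-2-yl)heptanal
Conditions: H5IO6, THF/H2O, 0 °C → rt
Reagents that add atoms: water O
Why: periodic acid hydrolyses the epoxide and cleaves the 1,2-diol (Malaprade glycol cleavage); the isopropenyl-bearing stereocentre of (R)-limonene is not touched.

Step 13
Reactants: 18
Product: 19 (4R)-7-methyl-4-(prop-1-en-2-yl)octa-1,7-diene
Conditions: Ph3PCH3Br, KOt-Bu, THF, 0 °C; then 18, −78 °C → rt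
Reagents that add atoms: methyltriphenylphosphonium bromide C[P+](c1ccccc1)(c1ccccc1)c1ccccc1.[Br-]
Why: double Wittig methylenation of aldehyde and ketone with the non-stabilized ylide; the stereocentre is not alpha to either carbonyl and cannot epimerize.

Step 14
Reactants: 19
Product: 20 (4R)-7-methyl-4-(prop-1-en-2-yl)oct-7-en-1-ol
Conditions: (Sia)2BH, THF, −20 → 0 °C; then NaOH, H2O2, 0 °C
Reagents that add atoms: hydrogen peroxide OO
Why: anti-Markovnikov hydroboration–oxidation; the bulky dialkylborane should select the monosubstituted vinyl group over the two 1,1-disubstituted alkenes.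

Step 15
Reactants: 20
Product: 21 (4R)-7-methyl-4-(prop-1-en-2-yl)oct-7-enoic acid
Conditions: TEMPO (cat.), PhI(OAc)2, MeCN/H2O, rt
Reagents that add atoms: water O
Why: TEMPO/oxoammonium oxidation of the primary alcohol through the aldehyde hydrate to the acid leaves the alkenes untouched.

Step 16
Reactants: 21
Product: 22 methyl (4R)-7-methyl-4-(prop-1-en-2-yl)oct-7-enoate
Conditions: MeI, K2CO3, DMF, rt
Reagents that add atoms: iodomethane CI
Why: SN2 O-alkylation of the carboxylate gives the methyl ester that later serves as the C4 electrophile.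

Step 17
Reactants: 22
Product: 23 methyl (4R)-2-(diethoxyphosphoryl)-7-methyl-4-(prop-1-en-2-yl)oct-7-enoate (C2 epimers)
Conditions: LiN(i-Pr)2 (2.1 equiv), THF, −78 °C; ClP(O)(OEt)2, −78 → 0 °C; aq. NH4Cl
Reagents that add atoms: diethyl chlorophosphate CCOP(=O)(Cl)OCC
Why: phosphorylation of the ester enolate (O-phosphorylation, then base-induced 1,3-phosphoryl migration driven by deprotonation of the product) gives the Horner–Wadsworth–Emmons reagent.

Step 18
Reactants: 23; 16
Product: 24 methyl (4R)-7-methyl-2-[(2R)-5-methyl-2-(prop-1-en-2-yl)hex-5-en-1-yl]-4-{2-[(3S)-6-Ar-3-(3-methylbut-2-en-1-yl)-2,4-dioxo-3,4-dihydro-2H-pyran-3-yl]propan-2-yl}octa-2,6-dienoate (2E/2Z mixture)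
Conditions: 23, NaH, THF, 0 °C; then 16, −78 → 0 °C
Reagents that add atoms: none
Why: Horner–Wadsworth–Emmons olefination: the stabilized phosphonate anion should add to the aldehyde far faster than to the congested enol lactone, forming the C5–C6 bond; alkene geometry is irrelevant because the double bond is reduced in step 19.

Step 19
Reactants: 24
Product: 25 methyl (4R)-7-methyl-2-[(2R)-5-methyl-2-(prop-1-en-2-yl)hex-5-en-1-yl]-4-{2-[(3S)-6-Ar-3-(3-methylbut-2-en-1-yl)-2,4-dioxo-3,4-dihydro-2H-pyran-3-yl]propan-2-yl}oct-6-enoate (C2 epimers)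
Conditions: [(Ph3P)CuH]6 (5 mol %), PhMe2SiH, t-BuOH, PhMe, rt
Reagents that add atoms: none
Why: copper hydride conjugate reduction ([(Ph3P)CuH]6 with silane turnover, t-BuOH as proton source) should reduce only the α,β-unsaturated ester and leave the isolated alkenes and the donor-deactivated β-aryl-β-acyloxy enone; the C5 epimer mixture is inconsequential because C5 is re-enolized in step 20.

Step 20
Reactants: 25
Product: 28 (1R,5R,7R)-3-(3,4-bis{[tert-butyl(dimethyl)silyl]oxy}benzoyl)-4-hydroxy-8,8-dimethyl-1,7-bis(3-methylbut-2-en-1-yl)-5-[(2R)-5-methyl-2-(prop-1-en-2-yl)hex-5-en-1-yl]bicyclo[3.3.1]non-3-ene-2,9-dione, via lithium ester enolate 26 (not isolated), via ring B keto ester lithium diketonate 27 (not isolated)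
Conditions: LiN(SiMe3)2 (2.2 equiv), THF, −78 °C → rt (45 °C if ring A closure lags); AcOH
Reagents that add atoms: none
Why: Proposed new method: LiN(SiMe3)2 removes the only acidic C–H of 25 (C5–H; the pyranedione has no enolizable proton), enolate 26 attacks the enol-lactone carbonyl C9, and collapse of the tetrahedral intermediate expels the ring oxygen, which becomes the aroyl C=O and leaves C3 as the carbon of lithium 1,3-diketonate 27; C3 then attacks the C4 methyl ester held 1,3-diaxial to it, and loss of methoxide followed by deprotonation of the acidic triketone makes the sequence irreversible. The closest known reaction types are the diketene annulation of enolates (C-acylation by an enol lactone that releases a ketone enolate for a second Claisen condensation), carbanion-induced ring transformations of 2-pyranones and Dieckmann closures of bicyclo[3.3.1]nonane-2,4,9-triones; the relay through a pyran-2,4-dione that forms both rings and a quaternary bridgehead in one operation is the untested part. Ring B closes by a 6-(enolexo)-exo-trig acyl substitution (C5–C9) and ring A by a 6-exo-trig Claisen condensation of the diketonate (C3–C4), both allowed for six-membered rings. C1 and C7 are already set in 25 (steps 5 and 2), and the tether leaves C1 on one face of the flat pyranedione, so C5 can reach C9 only from that face; the new centre C5 is then decided by which enolate substituent lies over C2, and lithium bridging between the enolate oxygen and the Lewis-basic vinylogous-ester carbonyl of C2, together with the preference of the β-branched C10 chain for the outer position, should place C4 on the C2 face, the only arrangement that can close ring A. The step needs C- rather than O-acylation and attack at C9 rather than at C2 or at the aryl-bearing carbon: C9 is the only carbonyl with a leaving group within reach of a six-membered transition state, addition to the C2 ketone is a reversible aldol, attack at the aryl-bearing carbon would need an eight-membered ring, and an O-acyl isomer formed at the second stage should be converted into the C-acyl triketonate by the released methoxide.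

Step 21
Reactants: 28
Product: 29 (1R,5R,7R)-3-(3,4-dihydroxybenzoyl)-4-hydroxy-8,8-dimethyl-1,7-bis(3-methylbut-2-en-1-yl)-5-[(2R)-5-methyl-2-(prop-1-en-2-yl)hex-5-en-1-yl]bicyclo[3.3.1]non-3-ene-2,9-dione
Conditions: Bu4NF, AcOH (1:1), THF, 0 °C
Reagents that add atoms: none
Why: buffered fluoride cleavage of the two aryl silyl ethers; the AcOH buffer keeps the medium from turning basic, which should avoid oxidation of the catechol, and is too weakly acidic to cyclize the enol onto the alkenes.

**Compound list**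

1 | 5-methoxy-3,3-dimethyl-5-oxopentanoic acid | COC(=O)CC(C)(C)CC(=O)O | starting material
2 | (4S)-4-benzyl-1,3-oxazolidin-2-one | O=C1OC[C@H](Cc2ccccc2)N1 | starting material
3 | methyl 5-[(4S)-4-benzyl-2-oxo-1,3-oxazolidin-3-yl]-3,3-dimethyl-5-oxopentanoate | COC(=O)CC(C)(C)CC(=O)N1[C@@H](Cc2ccccc2)COC1=O | intermediate
4 | methyl (4S)-4-{[(4S)-4-benzyl-2-oxo-1,3-oxazolidin-3-yl]carbonyl}-3,3,7-trimethyloct-6-enoate | COC(=O)CC(C)(C)[C@H](CC=C(C)C)C(=O)N1[C@@H](Cc2ccccc2)COC1=O | intermediate
5 | methyl (4S)-4-(hydroxymethyl)-3,3,7-trimethyloct-6-enoate (hydroxy ester) | COC(=O)CC(C)(C)[C@H](CC=C(C)C)CO | intermediate (not isolated)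
6 | (5S)-4,4-dimethyl-5-(3-methylbut-2-en-1-yl)oxan-2-one | O=C1CC(C)(C)[C@H](CC=C(C)C)CO1 | intermediate
7 | (5S)-4,4-dimethyl-3,5-bis(3-methylbut-2-en-1-yl)oxan-2-one (C3 epimers) | O=C1OC[C@@H](CC=C(C)C)C(C)(C)C1CC=C(C)C | intermediate
8 | (3R,5S)-4,4-dimethyl-3,5-bis(3-methylbut-2-en-1-yl)-2-oxooxane-3-carboxylic acid (carboxyl trans to the C5 prenyl) | C1[C@@H](CC=C(C)C)C(C)(C)[C@@](CC=C(C)C)(C(=O)O1)C(=O)O | intermediate
9 | tert-butyl (3S,5S)-4,4-dimethyl-3,5-bis(3-methylbut-2-en-1-yl)-2-oxooxane-3-carboxylate | C1[C@@H](CC=C(C)C)C(C)(C)[C@@](CC=C(C)C)(C(=O)O1)C(=O)OC(C)(C)C | intermediate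
10 | 3,4-dihydroxybenzaldehyde | O=Cc1ccc(O)c(O)c1 | starting material
11 | 3,4-bis{[tert-butyl(dimethyl)silyl]oxy}benzaldehyde | O=Cc1ccc(O[Si](C)(C)C(C)(C)C)c(O[Si](C)(C)C(C)(C)C)c1 | intermediate
12 | 4-(2,2-dibromoethenyl)-1,2-bis{[tert-butyl(dimethyl)silyl]oxy}benzene | BrC(Br)=Cc1ccc(O[Si](C)(C)C(C)(C)C)c(O[Si](C)(C)C(C)(C)C)c1 | intermediate
13 | lithium 2-(3,4-bis{[tert-butyl(dimethyl)silyl]oxy}phenyl)ethyn-1-ide (lithium arylacetylide) | [Li]C#Cc1ccc(O[Si](C)(C)C(C)(C)C)c(O[Si](C)(C)C(C)(C)C)c1 | intermediate (not isolated)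
14 | tert-butyl (2S)-2-(3-Ar-prop-2-ynoyl)-2-[(3S)-3-(hydroxymethyl)-2,6-dimethylhept-5-en-2-yl]-5-methylhex-4-enoate | OC[C@@H](CC=C(C)C)C(C)(C)[C@@](CC=C(C)C)(C(=O)C#Cc1ccc(O[Si](C)(C)C(C)(C)C)c(O[Si](C)(C)C(C)(C)C)c1)C(=O)OC(C)(C)C | intermediate
15 | tert-butyl (2S)-2-(3-Ar-prop-2-ynoyl)-2-[(3S)-3-formyl-2,6-dimethylhept-5-en-2-yl]-5-methylhex-4-enoate | O=C[C@@H](CC=C(C)C)C(C)(C)[C@@](CC=C(C)C)(C(=O)C#Cc1ccc(O[Si](C)(C)C(C)(C)C)c(O[Si](C)(C)C(C)(C)C)c1)C(=O)OC(C)(C)C | intermediate
16 | (2S)-2-{2-[(3S)-6-Ar-3-(3-methylbut-2-en-1-yl)-2,4-dioxo-3,4-dihydro-2H-pyran-3-yl]propan-2-yl}-5-methylhex-4-enal | O=C[C@@H](CC=C(C)C)C(C)(C)[C@@](CC=C(C)C)(C(=O)C=C(c1ccc(O[Si](C)(C)C(C)(C)C)c(O[Si](C)(C)C(C)(C)C)c1)O2)C2=O | intermediate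
17 | (4R)-1-methyl-4-(prop-1-en-2-yl)-7-oxabicyclo[4.1.0]heptane ((R)-limonene 1,2-oxide, cis/trans) | CC12OC1C[C@@H](CC2)C(C)=C | starting material
18 | (3R)-6-oxo-3-(prop-1-en-2-yl)heptanal | O=CC[C@@H](CCC(C)=O)C(C)=C | intermediate
19 | (4R)-7-methyl-4-(prop-1-en-2-yl)octa-1,7-diene | C=CC[C@@H](CCC(C)=C)C(C)=C | intermediate
20 | (4R)-7-methyl-4-(prop-1-en-2-yl)oct-7-en-1-ol | OCCC[C@@H](CCC(C)=C)C(C)=C | intermediate
21 | (4R)-7-methyl-4-(prop-1-en-2-yl)oct-7-enoic acid | OC(=O)CC[C@@H](CCC(C)=C)C(C)=C | intermediate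
22 | methyl (4R)-7-methyl-4-(prop-1-en-2-yl)oct-7-enoate | COC(=O)CC[C@@H](CCC(C)=C)C(C)=C | intermediate
23 | methyl (4R)-2-(diethoxyphosphoryl)-7-methyl-4-(prop-1-en-2-yl)oct-7-enoate (C2 epimers) | CCOP(=O)(OCC)C(C[C@@H](CCC(C)=C)C(C)=C)C(=O)OC | intermediate
24 | methyl (4R)-7-methyl-2-[(2R)-5-methyl-2-(prop-1-en-2-yl)hex-5-en-1-yl]-4-{2-[(3S)-6-Ar-3-(3-methylbut-2-en-1-yl)-2,4-dioxo-3,4-dihydro-2H-pyran-3-yl]propan-2-yl}octa-2,6-dienoate (2E/2Z) | COC(=O)C(C[C@@H](CCC(C)=C)C(C)=C)=C[C@@H](CC=C(C)C)C(C)(C)[C@@](CC=C(C)C)(C(=O)C=C(c1ccc(O[Si](C)(C)C(C)(C)C)c(O[Si](C)(C)C(C)(C)C)c1)O2)C2=O | intermediate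
25 | methyl (4R)-7-methyl-2-[(2R)-5-methyl-2-(prop-1-en-2-yl)hex-5-en-1-yl]-4-{2-[(3S)-6-Ar-3-(3-methylbut-2-en-1-yl)-2,4-dioxo-3,4-dihydro-2H-pyran-3-yl]propan-2-yl}oct-6-enoate (C2 epimers) | COC(=O)C(C[C@@H](CCC(C)=C)C(C)=C)C[C@@H](CC=C(C)C)C(C)(C)[C@@](CC=C(C)C)(C(=O)C=C(c1ccc(O[Si](C)(C)C(C)(C)C)c(O[Si](C)(C)C(C)(C)C)c1)O2)C2=O | intermediate
26 | lithium ester enolate of 25 (C5=C4 enolate, geometry undefined) | [Li+].[O-]C(OC)=C(C[C@@H](CCC(C)=C)C(C)=C)C[C@@H](CC=C(C)C)C(C)(C)[C@@](CC=C(C)C)(C(=O)C=C(c1ccc(O[Si](C)(C)C(C)(C)C)c(O[Si](C)(C)C(C)(C)C)c1)O2)C2=O | intermediate (not isolated)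
27 | ring B keto ester lithium diketonate: lithium enolate of methyl (1S,3S,5R)-3-(3-Ar-3-oxopropanoyl)-4,4-dimethyl-3,5-bis(3-methylbut-2-en-1-yl)-1-[(2R)-5-methyl-2-(prop-1-en-2-yl)hex-5-en-1-yl]-2-oxocyclohexane-1-carboxylate (ester cis to the acyl chain) | [Li+].C=C(C)CC[C@H](C[C@]1(C(=O)OC)C[C@@H](CC=C(C)C)C(C)(C)[C@@](CC=C(C)C)(C(=O)C=C([O-])c2ccc(O[Si](C)(C)C(C)(C)C)c(O[Si](C)(C)C(C)(C)C)c2)C1=O)C(=C)C | intermediate (not isolated)
28 | (1R,5R,7R)-3-(3,4-bis{[tert-butyl(dimethyl)silyl]oxy}benzoyl)-4-hydroxy-8,8-dimethyl-1,7-bis(3-methylbut-2-en-1-yl)-5-[(2R)-5-methyl-2-(prop-1-en-2-yl)hex-5-en-1-yl]bicyclo[3.3.1]non-3-ene-2,9-dione | C=C(C)CC[C@H](C[C@@]12C[C@@H](CC=C(C)C)C(C)(C)[C@@](CC=C(C)C)(C(=O)C(C(=O)c3ccc(O[Si](C)(C)C(C)(C)C)c(O[Si](C)(C)C(C)(C)C)c3)=C1O)C2=O)C(=C)C | intermediate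
29 | (1R,5R,7R)-3-(3,4-dihydroxybenzoyl)-4-hydroxy-8,8-dimethyl-1,7-bis(3-methylbut-2-en-1-yl)-5-[(2R)-5-methyl-2-(prop-1-en-2-yl)hex-5-en-1-yl]bicyclo[3.3.1]non-3-ene-2,9-dione | C=C(C)CC[C@H](C[C@@]12C[C@@H](CC=C(C)C)C(C)(C)[C@@](CC=C(C)C)(C(=O)C(C(=O)c3ccc(O)c(O)c3)=C1O)C2=O)C(=C)C | target

**Step count and risks**

Total step count: 21. Longest linear sequence: 13 steps (steps 1–6, 9–11, 18–21).

Steps most likely to fail:

1. Step 20 (proposed method). Poor facial selectivity in the ring B closure, with the C5 enolate adding to C9 so that the ester lies on the face away from C2, would strand material as a ring B keto ester that cannot close ring A. The second acylation could also stall after O-acyl transfer. The fallback replaces the kinetic relay by a thermodynamically controlled double Dieckmann condensation and sets out from 25. DMAP-catalysed methanolysis of the enol lactone (MeOH, CH2Cl2, rt) should give the open-chain diester β-diketone F1. KOt-Bu in THF/t-BuOH (0 °C → rt) should then close ring B reversibly, so that retro-Dieckmann cleavage returns the wrong C5 epimer to F1, and close ring A irreversibly as the triketonate. The fallback returns to the route at 28; any material desilylated by the alkoxide is already 29.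

2. Step 18. The α-branched phosphonate anion may add too slowly to the hindered α-branched aldehyde, which would let attack on the pyranedione or epimerization at C7 compete. The fallback moves the C5–C6 bond formation to Lewis-acid conditions and sets out from 22 and 16. LiN(i-Pr)2/Me3SiCl should convert 22 into the methyl trimethylsilyl ketene acetal F2. Mukaiyama aldol addition of F2 to 16 (BF3·OEt2, CH2Cl2, −78 °C) should give the β-hydroxy ester F3. Burgess dehydration (PhMe, 50 °C) should then return to the route at 24.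

3. Step 9. Addition of the acetylide to the very congested lactone carbonyl may be sluggish, and retro-Claisen cleavage of the product by excess acetylide or alkoxide on warming is possible. The fallback goes through the aldehyde oxidation level and sets out from 9. i-Bu2AlH (CH2Cl2, −78 °C) should give the lactol F4. Addition of 13 (from 12 and n-BuLi, 3 equiv) to its open hydroxy aldehyde form should give the propargylic diol F5. MnO2 (CH2Cl2) should oxidize only the propargylic alcohol and return to the route at 14.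

Further compounds
F1 | step 20 | open-chain diester β-diketone (25 with the pyranedione opened by methanol: CO2Me on C1, free ArCOCH2CO group, C1 S) | COC(=O)C(C[C@@H](CCC(C)=C)C(C)=C)C[C@@H](CC=C(C)C)C(C)(C)[C@@](CC=C(C)C)(C(=O)CC(=O)c1ccc(O[Si](C)(C)C(C)(C)C)c(O[Si](C)(C)C(C)(C)C)c1)C(=O)OC
F2 | step 18 | methyl trimethylsilyl ketene acetal of 22: {[(4R)-1-methoxy-7-methyl-4-(prop-1-en-2-yl)octa-1,7-dien-1-yl]oxy}(trimethyl)silane | COC(O[Si](C)(C)C)=CC[C@@H](CCC(C)=C)C(C)=C
F3 | step 18 | β-hydroxy ester (3-hydroxy derivative of 25, C3 and C2 epimers) | COC(=O)C(C[C@@H](CCC(C)=C)C(C)=C)C(O)[C@@H](CC=C(C)C)C(C)(C)[C@@](CC=C(C)C)(C(=O)C=C(c1ccc(O[Si](C)(C)C(C)(C)C)c(O[Si](C)(C)C(C)(C)C)c1)O2)C2=O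
F4 | step 9 | lactol: tert-butyl (3S,5S)-2-hydroxy-4,4-dimethyl-3,5-bis(3-methylbut-2-en-1-yl)oxane-3-carboxylate (anomers) | C1[C@@H](CC=C(C)C)C(C)(C)[C@@](CC=C(C)C)(C(O)O1)C(=O)OC(C)(C)C
F5 | step 9 | propargylic diol: tert-butyl (2S)-2-(3-Ar-1-hydroxyprop-2-yn-1-yl)-2-[(3S)-3-(hydroxymethyl)-2,6-dimethylhept-5-en-2-yl]-5-methylhex-4-enoate (carbinol epimers) | OC[C@@H](CC=C(C)C)C(C)(C)[C@@](CC=C(C)C)(C(O)C#Cc1ccc(O[Si](C)(C)C(C)(C)C)c(O[Si](C)(C)C(C)(C)C)c1)C(=O)OC(C)(C)C
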